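## The problem

The target **25** is a C15 cage. A cyclobutane (C5–C6–C11–C10) carries on one face the enone bridge C6–C7(=O)–C8=C9(CH3)–C10, which makes a bicyclo[3.1.1]heptenone, and on the other face the four-carbon bridge C1–C2–C3–C4 (ring A), which ties the quaternary, methyl-bearing C11 to C5 through the gem-dimethyl carbon C4; C1 carries the tiglate and C3 the senecioate. This C1–C11 numbering is used for every compound below, and ring B is the six-membered ring C5–C10. Of the six stereocentres, C5, C6, C10 and C11 are locked by the cage and reduce to one question, the absolute sense of the C5/C10 pair. C1 and C3 are 1,3-trans on ring A, each next to a quaternary carbon. Ring A lies in the local mirror plane of the cage and its two faces differ only by the distant C7 carbonyl and C9 methyl group, so the cage cannot be relied on to set C3; C3 needs a reagent, and C1 can then be relayed from the C3 oxygen. The molecule is fragile in three places: the C6–C11 bond joins two acyl-bearing carbons of a strained ring and is open to reductive cleavage, a C1 ketone with oxygen at C3 can eliminate, and two equally neopentylic hydroxyls must receive two different unsaturated acyl groups. The feature that opens the structure is the 1,4-relation of the C7 carbonyl and the C1 oxygen across the C6–C11 bond: with C1 as a ketone, both ends of that bond are α-carbons of like polarity. If both ketones are enones (C7–C8=C9 and C1–C2=C3), each has a single α′ position, C6H2 and C11H, because C2 and C8 are vinylic and C4 is quaternary; the strain-free, cis-fused bicyclo[5.4.0]undecadienedione **16** therefore gives one bis-enolate, whose oxidation can close the cyclobutane.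

## Retrosynthesis

**25 ⇒ 22 + 23.** The last bond cut is the C1–O acyl bond. The tiglate is removed last, rather than the senecioate, because hydroxy ester **22** (senecioate already on O3) is the direct product of the reduction that sets C1, so no choice between two hydroxyls arises. The forward step must acylate a neopentylic secondary alcohol with tiglic acid **23** without moving the neighbouring ester.

**22 ⇒ 20 + 21.** The C1–H bond and the O3–acyl bond are cut together, back to β-hydroxy ketone **20** and 3-methylbut-2-enal **21** (Evans–Tishchenko). A hydroxyl-directed borohydride reduction would set C1 equally well but would leave a free 1,3-diol with two hindered hydroxyls of similar environment to tell apart. Here the mechanism leaves the acyl group on the oxygen that delivered the hydride. The precursor has one stereocentre and one ester fewer. The forward reaction must deliver hydride to C1 from the face of the C3 oxygen and accept a conjugated aldehyde as hydride source.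

**20 ⇒ 18.** The C3–O bond is cut to dienedione **18** (conjugate borylation, then oxidation). Epoxidation with reductive opening would reach the same compound but offers no comparable ligand control over a face that the substrate itself does not distinguish. Ring A of **18** has no sp3 stereocentre. The forward reaction must choose the disubstituted C2=C3 enone over the β,β-disubstituted C8=C9 enone and select the C3 face on the C10 side.

**18 ⇒ 16.** The C6–C11 bond is cut. It is the only cyclobutane bond whose two ends are both α to a carbonyl, hence the only one that can be made by joining two enolates; pairwise [2+2] cuts of the four-membered ring would demand a strained bridged diene instead. **16** has one ring, one bond, two stereocentres and all the strain less than **18**. The forward reaction asks for double α′-deprotonation and an oxidative 4-exo coupling, and only a cis-fused bicycle lets C6 reach C11.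

**16 ⇒ 14.** Both enone double bonds are removed in one operation: C2=C3 back to the saturated C1 ketone and C8=C9 back to the triisopropylsilyl enol ether of **14** (through bis(enol silane) **15**). Carrying the ring-B enone earlier is rejected, because next to a C11 ketone it would make C10–H the central proton of a vinylogous 1,3-diketone and endanger the ring fusion. The forward step needs kinetic enolisation of the C1 ketone toward C2, not C11.

**14 ⇒ 9.** The C11–CH3 bond is cut and the carbonyl is moved from C1 back to C11 (through **13**, **12** and **11**). This transposition is the price of the cycloaddition below, which needs its activating carbonyl on C11. Grignard addition and dehydration would be shorter but has no control over the direction of elimination. Enol triflate, methyl coupling and hydroboration would not tolerate the enol silane. α′-Hydroxylation, methyl addition, oxidation and samarium-mediated removal of the tertiary hydroxyl are each regiochemically unambiguous.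

**9 ⇒ 6 + 8.** The Diels–Alder cut of C5–C6 and C9–C10 gives 4,4-dimethylcyclohept-2-en-1-one **6** and siloxydiene **8**. Suprafacial addition to a (Z)-cycloalkenone gives the cis fusion for free, whereas annulations by conjugate addition and aldol closure would leave the fusion to equilibration. The siloxy group and the terminal methyl of **8** reinforce one regiochemistry, and the adduct keeps ring B masked as an enol silane. The forward reaction must overcome the neopentylic β-carbon of **6** and must take its absolute sense from a chiral Lewis acid.

**6 ⇒ 1 + 2; 8 ⇒ 7.** Enone **6** is cut to 3-methylcyclohex-2-en-1-one **1**: one methyl comes from methylmagnesium bromide **2** by conjugate addition, and the α-carbon comes from a one-carbon oxidative ring expansion of the regiodefined enol silane **3** through cyclopropane **4**. Diene **8** is the enol silane of (E)-pent-3-en-2-one **7**.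

## Roads not taken

**Alternative 1:** The cut is through C6–C7 and C9–C10, back to the ring-A-bridged bicyclo[1.1.0]butane **A2** and methylcyclopropenone **A3**. In the forward step [Rh(CO)2Cl]2 (monovalent rhodium) would open the acyl–vinyl bond of **A3**, and the rhodacycle would add across the central C6–C10 bond of **A2** to give **A1**.
- Merits: the step is convergent, makes the enone bridge and all four cage stereocentres at once, and arrives with the C1 and C3 oxygens already in place and differentiated. The end game after **A1** would be shorter than the chosen one and needs no late asymmetric step; in that respect it is the better route.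
- Weak points: **A2** is a bridged bicyclobutane with a quaternary carbon and two carbinol centres, at least as hard to make as the target's own cage. Its bridgeheads C6 and C10 differ only through the remote C1/C3 substituents, so nothing directs the acyl end of **A3** to C6 rather than C10; a diastereomer with the bridge turned end for end is expected alongside **A1**. Monovalent rhodium also isomerises bicyclobutanes to dienes.
- Comparison: the chosen plan is longer, but each bond has its regiochemistry fixed by constitution and the strained ring is made last from an unstrained bicycle.

**Alternative 2:** The cut is the C5–C10 bond, traced back to the N–H pyrrolidine **A5**, itself the product of an azomethine ylide [3+2] cycloaddition with a β,β-disubstituted acrylate. In the forward step N-amination with PhI(OH)OTs and ammonium carbamate would give an isodiazene, loss of N2 a 1,4-biradical, and collapse the cyclobutane **A4**.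
- Merits: catalytic asymmetric [3+2] cycloadditions are among the most dependable enantioselective reactions, so the absolute configuration would rest on firmer ground than a Diels–Alder reaction on a hindered cycloheptenone. All four cyclobutane centres are defined before the contraction.
- Weak points: the cycloaddition must create the quaternary C11 from a trisubstituted acrylate. The biradical is flanked by a quaternary carbon and two esters and can fragment into two alkenes. **A4** is only a monocyclic cyclobutane, so both the enone bridge and ring A remain to be closed onto a preformed strained ring, with two esters to differentiate.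
- Comparison: the chosen plan sets the less secure asymmetric Diels–Alder step against this, but after its key step the whole carbon cage exists, whereas **A4** is still two ring closures away from it.

**Alternative 3:** The cut is the C1–C2 bond, back to keto ester **A7**. In the forward step LiHMDS or KOtBu would enolise the methyl ketone at C2 and the enolate would attack the C1 ester on C11, closing ring A as the trione **A6**.
- Merits: both ring-A oxygens arrive with the ring closure, so no C–O bond has to be made later. Enolisation is unambiguous because C4 is quaternary, and the acidic C2–H of **A6** drives the condensation. On the oxygenation pattern this is better than the chosen plan, which needs a separate borylation.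
- Weak points: the real difficulty, the bicyclo[3.1.1]heptenone with quaternary C11 and the two side chains of **A7**, is left unsolved and would need a second strategy-level step. The closure is a seven-membered Claisen condensation onto an ester on a quaternary carbon. In **A6** the C1 and C3 carbonyls are both flanked by quaternary carbons, yet must be reduced to a trans diol with absolute control and then acylated with two different acids.
- Comparison: the chosen plan introduces the C3 and C1 oxygens one after the other, each with its own control element and each already differentiated.

Key step: step 11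

Remark 1: stereocentres that are planarised later (C9 in **9**–**15**, C1 in **11** and **12**, C11 in **12**–**16**) need no control; one epimer is drawn for each and both are carried forward.

Remark 2: the (S)-oxazaborolidinium catalyst of step 5 and (R,R)-QuinoxP* in step 12 are assumed to give the facial sense drawn; if either sense proves opposite, the mirror-image catalyst is used.

## Route

Step 1
Reactants: 1 3-methylcyclohex-2-en-1-one; 2 methylmagnesium bromide
Product: 3 3,3-dimethyl-1-(trimethylsilyloxy)cyclohex-1-ene
Conditions: MeMgBr, CuI (5 mol %), LiCl (10 mol %), Me3SiCl, THF, −40 → 0 °C; Et3N, pentane work-up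
Reagents that add atoms: chlorotrimethylsilane, C[Si](C)(C)Cl
Why: Copper-catalysed conjugate addition of the Grignard reagent, accelerated by Me3SiCl, builds the quaternary carbon (later C4) and traps the enolate as the silyl enol ether whose double bond points toward the new gem-dimethyl carbon, the regiochemistry that step 3 needs. No stereocentre is formed.

Step 2
Reactants: 3 3,3-dimethyl-1-(trimethylsilyloxy)cyclohex-1-ene
Product: 4 rac-5,5-dimethyl-1-(trimethylsilyloxy)bicyclo[4.1.0]heptane
Conditions: Et2Zn, CH2I2, CH2Cl2, 0 °C → rt
Reagents that add atoms: diiodomethane, ICI
Why: Simmons–Smith cyclopropanation (Et2Zn/CH2I2 variant) of the electron-rich silyl enol ether; the added CH2 becomes C10 of the target. The achiral alkene gives the racemic cyclopropane, whose stereocentres are lost in step 3.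

Step 3
Reactants: 4 rac-5,5-dimethyl-1-(trimethylsilyloxy)bicyclo[4.1.0]heptane
Product: 6 4,4-dimethylcyclohept-2-en-1-one, via 3-chloro-4,4-dimethylcycloheptan-1-one 5 (not isolated)
Conditions: FeCl3, DMF, 0 °C → rt; then NaOAc, MeOH, reflux
Reagents that add atoms: none
Why: FeCl3 oxidises the siloxycyclopropane by one electron, the internal cyclopropane bond breaks to a β-keto radical at the neopentylic carbon, and chlorine transfer gives β-chloroketone 5; NaOAc then eliminates HCl (oxidative one-carbon ring expansion of a cyclic ketone to the homologous enone). The quaternary γ-carbon rules out deconjugation.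

Step 4
Reactants: 7 (E)-pent-3-en-2-one
Product: 8 (E)-2-(triisopropylsilyloxy)penta-1,3-diene
Conditions: iPr3SiOTf, Et3N, Et2O, 0 °C → rt
Reagents that add atoms: triisopropylsilyl trifluoromethanesulfonate, CC(C)[Si](C(C)C)(C(C)C)OS(=O)(=O)C(F)(F)F
Why: Soft enolisation of the methyl ketone (silyl triflate and amine) removes an α′ proton and gives the cross-conjugated 2-siloxydiene with the (E)-propenyl unit intact. The triisopropylsilyl group is chosen because it should survive the Lewis acid of step 5 and the bases of steps 6–10.

Step 5
Reactants: 6 4,4-dimethylcyclohept-2-en-1-one; 8 (E)-2-(triisopropylsilyloxy)penta-1,3-diene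
Product: 9 cis-fused cycloadduct (C11 ketone; C7 triisopropylsilyl enol ether C7=C8; C9 methyl; 5R,10S; H5, H9 and H10 all syn)
Conditions: (S)-3,3-diphenyl-1-(o-tolyl)tetrahydropyrrolo[1,2-c][1,3,2]oxazaborole (20 mol %), Tf2NH (20 mol %), CH2Cl2, −78 → −20 °C
Reagents that add atoms: none
Why: Diels–Alder reaction under a triflimide-activated chiral oxazaborolidine, a catalyst type established for 2-cycloalkenone dienophiles and 2-siloxydienes; the siloxy group and the terminal methyl both direct the diene CH2 to the enone β-carbon (C5) and the methyl-bearing terminus to the α-carbon (C10). Suprafacial addition to the (Z)-enone fixes the cis ring fusion, the face left open by the catalyst fixes the absolute sense of C5/C10, and the endo transition state places the C9 methyl cis to C11 (C9 is erased in step 10).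

Step 6
Reactants: 9 cis-fused cycloadduct
Product: 11 1-hydroxy derivative of 9 (α′-hydroxy ketone), via potassium enolate 10 (not isolated)
Conditions: KN(SiMe3)2, THF, −78 °C; then 2-(phenylsulfonyl)-3-phenyloxaziridine, −78 °C; aq. NH4Cl
Reagents that add atoms: 2-(phenylsulfonyl)-3-phenyloxaziridine, O=S(=O)(c1ccccc1)N1OC1c1ccccc1
Why: Kinetic deprotonation by the bulky amide occurs at the C1 methylene, not at the doubly branched ring-fusion carbon C10, and the enolate is hydroxylated by the N-sulfonyloxaziridine (enolate oxidation). The C1 configuration is irrelevant because C1 is oxidised in step 8.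

Step 7
Reactants: 11 α′-hydroxy ketone; 2 methylmagnesium bromide
Product: 12 1,11-diol with the new C11 methyl group
Conditions: MeMgBr, CeCl3, THF, −78 → 0 °C
Reagents that add atoms: none
Why: Organocerium-mediated 1,2-addition of the methyl Grignard reagent to the hindered α-oxido ketone installs the C11 methyl group; CeCl3 suppresses enolisation toward C10 and so protects the ring fusion. Both C11 epimers serve.

Step 8
Reactants: 12 1,11-diol
Product: 13 tertiary α-ketol (C1 ketone, C11 hydroxyl and methyl)
Conditions: Dess–Martin periodinane, NaHCO3, CH2Cl2, 0 °C → rt
Reagents that add atoms: none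
Why: Dess–Martin oxidation can only touch the secondary C1 carbinol and gives the tertiary α-ketol; the bicarbonate buffer protects the silyl enol ether from the acetic acid released.

Step 9
Reactants: 13 tertiary α-ketol
Product: 14 C1 ketone with C11 H and CH3 (C7 silyl enol ether retained)
Conditions: SmI2 (2.5 equiv), THF–MeOH, −78 °C
Reagents that add atoms: none
Why: SmI2 reduces the ketone to a ketyl, the α-hydroxyl is expelled and a second electron gives the samarium enolate, which methanol protonates at C11 (reductive cleavage of an α-heterosubstituted ketone). With steps 6–8 this moves the carbonyl from C11 to C1 and methylates C11; the C11 configuration is free because C11 becomes an enolate carbon in step 11.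

Step 10
Reactants: 14 C1 ketone
Product: 16 cis-fused bis-enone (5R,10S)-4,4,9,11-tetramethylbicyclo[5.4.0]undeca-2,8-diene-1,7-dione in core numbering, via bis(silyl enol ether) 15 (not isolated)
Conditions: LiN(iPr)2, Me3SiCl, THF, −78 °C; then Pd(OAc)2 (2.4 equiv), DMSO–MeCN, 40 °C
Reagents that add atoms: none
Why: LiN(iPr)2 with internal Me3SiCl quench gives the kinetic enol silane toward the C2 methylene rather than the C11 methine; Pd(OAc)2 then turns both silyl enol ethers into palladium enolates at C2 and C8, and β-hydride elimination from C3 and C9 gives the two enones (Saegusa–Ito oxidation). The C9 stereocentre disappears, and C2 and C8 are now blocked as vinylic positions.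

Step 11
Reactants: 16 cis-fused bis-enone
Product: 18 tricyclic dienedione (5S,6R,10R,11R; C1 ketone, C2=C3, C7 enone, new C6–C11 bond), via dilithium bis(dienolate) 17 (not isolated)
Conditions: LiN(iPr)2 (2.3 equiv), THF, −78 °C; then Fe(acac)3 (2.2 equiv), THF, −78 °C → rt, 0.01 M
Reagents that add atoms: none
Why: Two equivalents of LiN(iPr)2 remove the only α′ protons of the two enones (C6–H and C11–H; C2 and C8 are vinylic, C4 is quaternary, and kinetic deprotonation avoids the γ sites C10–H and the C9 methyl), giving bis(dienolate) 17. Fe(acac)3 oxidises one enolate by one electron to an α-keto radical, which adds to the carbon of the second enolate, and a second electron transfer to iron turns the resulting ketyl radical anion into the 1,4-diketone. The closest known reactions are intramolecular oxidative couplings of ketone and amide enolates with Fe(acac)3 or copper carboxylates, and the oxidative closure of 1,6-diester dianions to cyclobutane-1,2-diesters. The cyclobutane C5–C6–C11–C10 closes in a 4-exo-trig sense (the C11=C1 enolate bond stays outside the new ring), and the same bond completes the bicyclo[3.1.1]heptenone. C6 and C11 are set by geometry, not by a reagent: in the cis-fused bicycle the two enolate carbons are gauche across C5–C10 and C1 is tied to C5 through C2–C4, so C11 can only bond with its methyl group on the enone side and C6 with its hydrogen outward. The step needs intramolecular C–C coupling to win over dimerisation and O–C coupling; high dilution and the proximity of the two α-carbons favour it, and 18 is protected from further oxidation because C6 is then a bridgehead and C11 quaternary.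

Step 12
Reactants: 18 tricyclic dienedione
Product: 20 (3R)-3-hydroxy tricyclic diketone (β-hydroxy ketone), via C3 pinacol boronate 19 (not isolated)
Conditions: CuCl (5 mol %), NaOtBu (10 mol %), (R,R)-QuinoxP* (6 mol %), B2pin2, MeOH, THF, rt; then NaBO3·4H2O, THF–H2O, rt
Reagents that add atoms: sodium perborate, [Na+].[Na+].O[B-]1(O)OO[B-](O)(O)OO1
Why: Copper–boryl conjugate addition goes to the disubstituted C2=C3 enone and leaves the β,β-disubstituted, bridge-bound C8=C9 enone. Because the ring-A enone lies in the local mirror plane of the cage, the face is chosen by the P-chiral ligand, which is to deliver boron to the C3 face on the C10 side. Perborate oxidises the C–B bond with retention and is too mild to epoxidise the remaining enone.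

Step 13
Reactants: 20 β-hydroxy ketone; 21 3-methylbut-2-enal
Product: 22 (1R,3R)-1-hydroxy-3-(3-methylbut-2-enoyloxy) tricyclic enone
Conditions: 3-methylbut-2-enal (5 equiv), SmI2 (30 mol %, premixed with the aldehyde), THF, −10 °C
Reagents that add atoms: none
Why: Evans–Tishchenko reaction: the C3 hydroxyl and the enal form a hemiacetal held to the C1 carbonyl by the samarium alkoxide catalyst, and its hydride is delivered intramolecularly to C1 on the face of the C3 oxygen, so the new C1 hydroxyl is trans (1,3-anti) to C3–O. The oxidised hemiacetal stays on O3 as the 3-methylbut-2-enoate, so the senecioate is installed and the two hydroxyls are differentiated in the same step. SmI2 is premixed with the aldehyde so that no divalent samarium meets the strained diketone.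

Step 14
Reactants: 22 hydroxy senecioate; 23 tiglic acid
Product: 25 target CNP0277258.1, via tiglic 2,4,6-trichlorobenzoic anhydride 24 (not isolated)
Conditions: tiglic acid, 2,4,6-trichlorobenzoyl chloride, Et3N, toluene, rt; then 22, DMAP, toluene, 60 °C
Reagents that add atoms: none
Why: Yamaguchi esterification: mixed anhydride 24 and DMAP acylate the remaining neopentylic C1 hydroxyl. The (E)-configured tiglate is the stable isomer, and the trans-1,3 arrangement disfavours migration of the C3 ester.

## Compound list

1 | 3-methylcyclohex-2-en-1-one | CC1=CC(=O)CCC1 | starting material
2 | methylmagnesium bromide | C[Mg]Br | starting material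
3 | 3,3-dimethyl-1-(trimethylsilyloxy)cyclohex-1-ene | CC1(C)CCCC(O[Si](C)(C)C)=C1 | intermediate
4 | rac-5,5-dimethyl-1-(trimethylsilyloxy)bicyclo[4.1.0]heptane | CC1(C)CCCC2(O[Si](C)(C)C)CC12 | intermediate
5 | rac-3-chloro-4,4-dimethylcycloheptan-1-one (not isolated) | CC1(C)CCCC(=O)CC1Cl | intermediate
6 | 4,4-dimethylcyclohept-2-en-1-one | CC1(C)CCCC(=O)C=C1 | intermediate
7 | (E)-pent-3-en-2-one | C/C=C/C(C)=O | starting material
8 | (E)-2-(triisopropylsilyloxy)penta-1,3-diene | C/C=C/C(=C)O[Si](C(C)C)(C(C)C)C(C)C | intermediate
9 | cis-fused cycloadduct: C11 ketone, C7 triisopropylsilyl enol ether (C7=C8), C4 gem-dimethyl, C9 methyl; 5R,10S, H5/H9/H10 all syn | C1CCC(C)(C)[C@@H]2CC(O[Si](C(C)C)(C(C)C)C(C)C)=C[C@H](C)[C@@H]2C1=O | intermediate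
10 | potassium enolate of 9 (O–C11=C1; not isolated) | C=1CCC(C)(C)[C@@H]2CC(O[Si](C(C)C)(C(C)C)C(C)C)=C[C@H](C)[C@@H]2C=1[O-].[K+] | intermediate
11 | 1-hydroxy derivative of 9 (C1 epimers, one drawn) | O[C@@H]1CCC(C)(C)[C@@H]2CC(O[Si](C(C)C)(C(C)C)C(C)C)=C[C@H](C)[C@@H]2C1=O | intermediate
12 | 1,11-diol with C11 methyl (C1 and C11 epimers, one drawn) | O[C@@H]1CCC(C)(C)[C@@H]2CC(O[Si](C(C)C)(C(C)C)C(C)C)=C[C@H](C)[C@@H]2[C@@]1(C)O | intermediate
13 | tertiary α-ketol: C1 ketone, C11 hydroxyl and methyl (C11 epimers, one drawn) | O=C1CCC(C)(C)[C@@H]2CC(O[Si](C(C)C)(C(C)C)C(C)C)=C[C@H](C)[C@@H]2[C@@]1(C)O | intermediate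
14 | C1 ketone with C11 H/CH3, C7 silyl enol ether (5R,10S; C11 epimers, 11R drawn) | O=C1CCC(C)(C)[C@@H]2CC(O[Si](C(C)C)(C(C)C)C(C)C)=C[C@H](C)[C@@H]2[C@H]1C | intermediate
15 | bis(silyl enol ether): C1 trimethylsilyl (C1=C2) and C7 triisopropylsilyl (C7=C8); not isolated | C[Si](C)(C)OC1=CCC(C)(C)[C@@H]2CC(O[Si](C(C)C)(C(C)C)C(C)C)=C[C@H](C)[C@@H]2[C@H]1C | intermediate
16 | cis-fused bis-enone, 4,4,9,11-tetramethylbicyclo[5.4.0]undeca-2,8-diene-1,7-dione in core numbering (5R,10S; C11 epimers, 11R drawn) | O=C1C=CC(C)(C)[C@@H]2CC(=O)C=C(C)[C@@H]2[C@H]1C | intermediate
17 | dilithium bis(dienolate) of 16 (O–C1=C11 and O–C7=C6; not isolated) | [Li+].[Li+].[O-]C=1C=CC(C)(C)[C@@H]2C=C([O-])C=C(C)[C@@H]2C=1C | intermediate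
18 | tricyclic dienedione (5S,6R,10R,11R): 16 with the C6–C11 bond | O=C1C=CC(C)(C)[C@@H]2[C@H]3C(=O)C=C(C)[C@@H]2[C@]31C | intermediate
19 | (3R)-3-(pinacolatoboryl) tricyclic diketone (not isolated) | O=C1C[C@@H](B4OC(C)(C)C(C)(C)O4)C(C)(C)[C@@H]2[C@H]3C(=O)C=C(C)[C@@H]2[C@]31C | intermediate
20 | (3R)-3-hydroxy tricyclic diketone (C1 ketone, C7 enone) | O=C1C[C@@H](O)C(C)(C)[C@@H]2[C@H]3C(=O)C=C(C)[C@@H]2[C@]31C | intermediate
21 | 3-methylbut-2-enal | CC(C)=CC=O | starting material
22 | (1R,3R)-1-hydroxy-3-(3-methylbut-2-enoyloxy) tricyclic enone | O[C@@H]1C[C@@H](OC(=O)C=C(C)C)C(C)(C)[C@@H]2[C@H]3C(=O)C=C(C)[C@@H]2[C@]31C | intermediate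
23 | tiglic acid, (E)-2-methylbut-2-enoic acid | C/C=C(\C)C(=O)O | starting material
24 | (E)-2-methylbut-2-enoic 2,4,6-trichlorobenzoic anhydride (not isolated) | C/C=C(\C)C(=O)OC(=O)c1c(Cl)cc(Cl)cc1Cl | intermediate
25 | CNP0277258.1, (1R,3R,5S,6R,10R,11R)-1-tigloyloxy-3-senecioyloxy tricyclic enone | C/C=C(\C)C(=O)O[C@@H]1C[C@@H](OC(=O)C=C(C)C)C(C)(C)[C@@H]2[C@H]3C(=O)C=C(C)[C@@H]2[C@]31C | target

## Step count and least certain steps

Total: 14 steps. Longest linear sequence: 13 steps (steps 1–3 and 5–14, from **1**); step 4 is a one-step side branch.

**Step 11 (key step).** The likeliest failure is that intramolecular C–C coupling loses to dimerisation, O–C coupling or simple re-protonation, because closing the four-membered ring costs strain and the tetrasubstituted C11 enolate is hindered. Incomplete deprotonation of the tertiary C11–H, followed by proton transfer to the γ-dienolate, is a second risk. The fallback makes the same bond by a two-electron path. It sets out from **16**: one equivalent of LiN(iPr)2 enolises the more accessible C6, and N-bromosuccinimide gives the 6-bromo bis-enone F1. KOtBu in tBuOH–THF then forms the C11 enolate, which displaces bromide in a 4-exo-tet alkylation and returns to **18**. The C6 bromide can epimerise, so the epimer with bromine anti to C11 is always available.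

**Step 5.** The neopentylic β-carbon of **6** may make the cycloaddition too slow at temperatures where the catalyst still controls the face. This would lead to low conversion, erosion of enantioselectivity, loss of the silyl group from the diene, or Lewis-acid epimerisation at C10 toward the trans-fused ketone. The fallback sets out from **6** and **8**: the cycloaddition is run with an achiral Lewis acid (EtAlCl2, CH2Cl2, −78 °C) and the racemate is separated by preparative chromatography on a chiral stationary phase. The enantiomer of 9, F2, is discarded and the route is rejoined at **9**.

**Step 12.** Copper–boryl addition at the neopentylic C3 may be sluggish, which would let borylation at C9 compete, or the ligand may fail to control a face on which the substrate has no say. The fallback sets out from **18**: nucleophilic epoxidation with tBuOOH and DBU attacks the same enone with a small nucleophile and gives the C2–C3 epoxy ketone with oxygen on the C10 side, F3, together with its diastereomer F4. After separation, F3 is opened at C2 with the selenide reagent made from (PhSe)2 and NaBH4 in EtOH–AcOH, which returns to **20**.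

**Step 13.** Hemiacetal formation and hydride transfer may be slow with the conjugated, less electrophilic enal. Retro-aldol cleavage or dehydration of **20** back to **18** could then take over. The fallback sets out from **20**: Evans–Saksena reduction with Me4NBH(OAc)3 in MeCN–AcOH gives the anti-1,3-diol F5 by the same intramolecular hydride delivery. Yamaguchi tigloylation is expected to take the C1 hydroxyl first, because its neighbour C11 is tied back in the cyclobutane while C3 sits beside the gem-dimethyl group, and gives the C1 tiglate F6. Esterification of the C3 hydroxyl with 3-methylbut-2-enoic acid under the same conditions rejoins the route at **25**. This fallback depends on a site selectivity that the main route avoids.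

**Step 10.** Oxidation of the robust triisopropylsilyl enol ether by Pd(OAc)2 may be incomplete, or enolisation of **14** may partly go toward C11. The fallback sets out from **14**: LiN(iPr)2 followed by PhSeCl (two equivalents) selenenylates the lithium enolate at C2 and the silyl enol ether at C8 to give the 2,8-bis(phenylseleno) diketone F7. H2O2 and pyridine then give both enones by selenoxide syn-elimination, which can only go toward C3 and C9, and the route is rejoined at **16**.

## Further compounds

F1 | step 11 | 6-bromo derivative of 16 (C6 epimers, interconverting) | O=C1C=CC(C)(C)[C@@H]2C(Br)C(=O)C=C(C)[C@@H]2[C@H]1C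
F2 | step 5 | enantiomer of 9 | C1CCC(C)(C)[C@H]2CC(O[Si](C(C)C)(C(C)C)C(C)C)=C[C@@H](C)[C@H]2C1=O
F3 | step 12 | C2–C3 epoxide of 18, oxygen on the C10 side | O=C1[C@H]4O[C@H]4C(C)(C)[C@@H]2[C@H]3C(=O)C=C(C)[C@@H]2[C@]31C
F4 | step 12 | C2–C3 epoxide of 18, oxygen on the C6 side | O=C1[C@@H]4O[C@@H]4C(C)(C)[C@@H]2[C@H]3C(=O)C=C(C)[C@@H]2[C@]31C
F5 | step 13 | (1R,3R)-1,3-dihydroxy tricyclic enone (anti-diol) | O[C@@H]1C[C@@H](O)C(C)(C)[C@@H]2[C@H]3C(=O)C=C(C)[C@@H]2[C@]31C
F6 | step 13 | (1R,3R)-1-tigloyloxy-3-hydroxy tricyclic enone | C/C=C(\C)C(=O)O[C@@H]1C[C@@H](O)C(C)(C)[C@@H]2[C@H]3C(=O)C=C(C)[C@@H]2[C@]31C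
F7 | step 10 | 2,8-bis(phenylseleno)-1,7-diketone (C2 and C8 epimers) | O=C1C([Se]c3ccccc3)CC(C)(C)[C@@H]2CC(=O)C([Se]c4ccccc4)[C@H](C)[C@@H]2[C@H]1C
A1 | alternative 1 | tricyclic enone with C1 hydroxyl and C3 silyl ether | O[C@@H]1C[C@@H](O[Si](C)(C)C(C)(C)C)C(C)(C)[C@@H]2[C@H]3C(=O)C=C(C)[C@@H]2[C@]31C
A2 | alternative 1 | ring-A-bridged bicyclo[1.1.0]butane with C1 hydroxyl and C3 silyl ether | O[C@@H]1C[C@@H](O[Si](C)(C)C(C)(C)C)C(C)(C)[C@@H]2[C@H]3[C@@H]2[C@]31C
A3 | alternative 1 | methylcyclopropenone | CC1=CC1=O
A4 | alternative 2 | cyclobutane diester with all four ring stereocentres | COC(=O)[C@H]1[C@H](C(C)(C)C=C)[C@@H](C(=O)OC(C)(C)C)[C@]1(C)CO[Si](C)(C)C(C)(C)C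
A5 | alternative 2 | N–H pyrrolidine precursor of A4 | COC(=O)[C@H]1[C@H](C(C)(C)C=C)N[C@@H](C(=O)OC(C)(C)C)[C@]1(C)CO[Si](C)(C)C(C)(C)C
A6 | alternative 3 | tricyclic trione (C1 and C3 ketones, C7 enone) | O=C1CC(=O)C(C)(C)[C@@H]2[C@H]3C(=O)C=C(C)[C@@H]2[C@]31C
A7 | alternative 3 | bicyclo[3.1.1]heptenone keto ester (C11 methyl ester, C5 2-methyl-3-oxobutan-2-yl) | CC(=O)C(C)(C)[C@@H]1[C@H]2C(=O)C=C(C)[C@@H]1[C@]2(C(=O)OC)C
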